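The numbers in the tables are calculated with constants of no real substance; scatter was added.

The vessel is closed, stirred and held at one temperature; in it E and X give J. The flasks birch, oak and elm have been read, and the ash flask has not.

| flask | E | X | time |
|---|---|---|---|
| birch | 0.500 M | 1.00 M |  |
| oak | 0.200 M | 0.700 M |  |
| elm | 1.00 M | 1.00 M |  |
| ash | 2.00 M | 4.00 M | 6.0 min |

- birch run (time / min: [E] / M): 1.2: 0.342; 2.4: 0.269; 3.6: 0.223; 4.8: 0.191; 6.0: 0.169
- oak run (time / min: [E] / M): 1.2: 0.142; 2.4: 0.126; 3.6: 0.098; 4.8: 0.093; 6.0: 0.070
- elm run (time / min: [E] / M): 1.2: 0.746; 2.4: 0.642; 3.6: 0.588; 4.8: 0.545; 6.0: 0.523

(scatter of a reading: 0.007 M)

- Overall: E + X -> J.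
- Constant volume, constant temperature.
- Bound and free are read together.
- "The second partner" is X.
- An order is taken over about fifteen percent of the charge, up and down.

- how the opening rate goes with [E] round the charge of the birch run: the exponent of the rate at two percent of E gone to J (one fixed amount of J, the same in the runs compared)
- how the opening rate goes with [X] round the charge of the birch run: the exponent of the rate at two percent of E gone to J
- the oak run starts with 0.300 M less of E and of X than the birch run, and with no J. Compared where both hold the same amount of E, once fifteen percent of what the oak run was charged with has turned into J, is the oak run faster, slower or alike (within a tenth)?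
- E in the ash run at 6.0 min, as a share of the E charged
- which of these the readings show (the product binds the substrate / nothing beyond the main steps / the by-product binds the second partner / two substrates go astray together / the second partner pairs with itself / the substrate pairs with itself)

The elm flask and the birch flask hold the same c(X), 1.00 M, but elm holds twice the E of birch. In the elm flask c(E) drops by 0.254 M in the first interval and by 0.0220 M in the last, a factor of 11.5. A one-for-one loss of X in elm allows a factor of at most 3.66, which is smaller, so X is going faster than E.

My own reckoning takes two X lost per J, so that c(X) free is the charge less twice the J made. The quantity to carry is then the reach, the J that a charge of X can pay for, which is half of the X charged: 2.00 M in the ash flask and 0.500 M in the elm flask. In elm the reach is less than the E charged, which makes X the limiting reagent, and c(E) in elm still reads 0.523 M at 6.0 min, above the 0.500 M that the reach leaves. Birch has the same reach, but that equals its whole charge of E, so c(E) in birch goes on down to 0.169 M.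

The ash flask holds 4.00 times the E and 4.00 times the X of birch, so at the charge c(X) is twice c(E) in both. The rate then goes as the square of c(E), and 1/c(E) gains the same amount in the same time. Birch gains 3.92 /M by 6.0 min, so ash should hold 0.226 M, or 11.3 % of its charge, give or take 0.63 percentage points from the scatter of that one reading.

The forecast gives orders of 1.02 in E and 1.02 in X, an oak flask that is faster, and 10.9 % for ash, a little below my figure. Its verdict is that the by-product binds the second partner, on the ground that “each J formed costs two X”.

    E + X → J + Z (0.3330 /M/min)
    X + Z ⇌ XZ, settled at all times (106.0 /M)

The ash flask holds 10.8 % of its E at 6.0 min, the orders are 1.0 and 1.0, the oak flask is faster, and the readings show that the by-product binds the second partner. A fit with two substrates going astray together puts ash at 4.04 %, and a reading there would have made the forecast wrong. In the ash flask, E + X ran while X + Z stood paired as XZ, and J came to 1.78 M of a reach of 2.00 M. The elm flask came to its reach of 0.500 M, half of its E, at 7.94 min.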